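Numbering: C1 (ester C=O) to C16 (propyl CH3). Ring B = O–O plus C3–C6 (C6 is the ketal carbon). Ring A = O–O plus C10–C13.
Cuts: the ester goes back to the C1 aldehyde. Both C–O bonds of ring B (C3–O, C6–O) go back to O2 and an acyclic (2E,4E)-6-methoxy-2,4-dienal. Then C4=C5 (metathesis), C5–C6 (vinyl addition) and C7=C8 (Wittig, then C=C reduction). Both C–O bonds of ring A (C10–O, C13–O) go back to O2 and (2E,4E)-nona-2,4-dienal.
Enabling feature: in each ring the four carbons are the β, γ, δ and ε carbons of a carbonyl two atoms outside the ring (C1 for C3–C6, C8 for C10–C13). A secondary amine on that carbonyl turns them into the terminal diene of a trienamine, and the C6 methoxy group is simply the ε-substituent of the dienal.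
Forward: ring A first (step 1), chain grown from C8 to C1 (steps 2–6), ring B closed last (step 7), aldehyde helper oxidised to the methyl ester (steps 8–9).
Stereochemistry: one catalyst, (R)-diphenylprolinol trimethylsilyl ether, fixes C10 and C3 by face shielding. C13 and C6 follow from suprafacial O2 addition and the diene geometry. C6 of the precursor is stereoconvergent.

Key step: step 7

Assumption: compounds 6–8 are carried as mixtures of C6 epimers (SMILES without descriptor at that carbon), because this centre is planarised in step 7.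

Step 1
Reactants: 1 (2E,4E)-nona-2,4-dienal
Product: 3 2-[(3R,6S)-6-propyl-3,6-dihydro-1,2-dioxin-3-yl]acetaldehyde, via trienamine 2 (not isolated)
Conditions: O2, TPP (1 mol %), 530 nm LED, (R)-2-[diphenyl(trimethylsilyloxy)methyl]pyrrolidine (20 mol %), 2-FC6H4CO2H (20 mol %), CH2Cl2, 0 °C
Reagents that add atoms: dioxygen, O=O
Why: Proposed new method: the amine converts 1 into the all-E trienamine 2 by loss of an ε-hydrogen, and singlet oxygen, an electrophilic hetero-dienophile that ignores electron-poor 1, should add suprafacially across the β and ε carbons ([4+2]) from the face left open by the CPh2(OSiMe3) group, which sets ring carbon C3 as R, while the E,E geometry of the reacting diene relays this to the cis-related C6 (S); the closest known reaction types are the trienamine-catalysed Diels–Alder and thio-Diels–Alder reactions of 2,4-dienals, the [4+2] photooxygenation of (E,E)-dienes to cis-3,6-dihydro-1,2-dioxines and the amine-catalysed α-oxygenation of aldehydes with singlet oxygen.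

Step 2
Reactants: 3 2-[(3R,6S)-6-propyl-3,6-dihydro-1,2-dioxin-3-yl]acetaldehyde
Product: 4 (2E)-4-[(3R,6S)-6-propyl-3,6-dihydro-1,2-dioxin-3-yl]but-2-enal
Conditions: Ph3P=CHCHO (1.1 equiv), CH2Cl2, 25 °C
Reagents that add atoms: (triphenylphosphoranylidene)acetaldehyde, O=CC=P(c1ccccc1)(c1ccccc1)c1ccccc1
Why: The Wittig reaction of a formyl-stabilised ylide is E-selective and essentially neutral, so the aldehyde should be olefinated faster than the weakly basic ylide can cause β-elimination or Kornblum–DeLaMare opening of the dialkyl dioxine, and no stereocentre is touched.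

Step 3
Reactants: 4 (2E)-4-[(3R,6S)-6-propyl-3,6-dihydro-1,2-dioxin-3-yl]but-2-enal
Product: 5 4-[(3R,6S)-6-propyl-3,6-dihydro-1,2-dioxin-3-yl]butanal
Conditions: Hantzsch ester (1.1 equiv), Bn2NH2+ CF3CO2− (10 mol %), THF, 0 °C to rt
Reagents that add atoms: none
Why: Iminium-catalysed transfer hydrogenation (organocatalytic conjugate reduction of enals) delivers hydride only to the β-carbon of the iminium ion, so the ring alkene and the O–O bond, which would not survive catalytic hydrogenation, stay intact.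

Step 4
Reactants: 5 4-[(3R,6S)-6-propyl-3,6-dihydro-1,2-dioxin-3-yl]butanal
Product: 6 6-[(3R,6S)-6-propyl-3,6-dihydro-1,2-dioxin-3-yl]hex-1-en-3-ol (both carbinol epimers)
Conditions: CH2=CHMgBr (1.1 equiv, added slowly to 5), THF, −78 °C; then H2O
Reagents that add atoms: vinylmagnesium bromide, C=C[Mg]Br
Why: Grignard 1,2-addition to an unhindered aldehyde at −78 °C is much faster than attack on a di-sec-alkyl peroxide or deprotonation next to it, and the new carbinol centre is deliberately left uncontrolled because step 7 erases it.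

Step 5
Reactants: 6 6-[(3R,6S)-6-propyl-3,6-dihydro-1,2-dioxin-3-yl]hex-1-en-3-ol
Product: 7 (3R,6S)-3-(4-methoxyhex-5-en-1-yl)-6-propyl-3,6-dihydro-1,2-dioxine (both ether epimers)
Conditions: MeOTf, 2,6-di-tert-butylpyridine, CH2Cl2, 0 °C to rt
Reagents that add atoms: methyl trifluoromethanesulfonate, COS(=O)(=O)C(F)(F)F
Why: O-Methylation with methyl triflate and a hindered, non-nucleophilic pyridine avoids the alkoxide bases that would open the dioxine by Kornblum–DeLaMare elimination.

Step 6
Reactants: 7 (3R,6S)-3-(4-methoxyhex-5-en-1-yl)-6-propyl-3,6-dihydro-1,2-dioxine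
Product: 8 (2E,4E)-6-methoxy-9-[(3R,6S)-6-propyl-3,6-dihydro-1,2-dioxin-3-yl]nona-2,4-dienal (both C6 epimers)
Conditions: Hoveyda–Grubbs II (5 mol %), (2E,4E)-hexa-2,4-dienal (4 equiv), CH2Cl2, 40 °C
Reagents that add atoms: (2E,4E)-hexa-2,4-dienal, C/C=C/C=C/C=O
Why: Ene–diene cross metathesis engages the distal, more electron-rich propenyl C=C of the dienal and should give the (E,E)-dienal with loss of propene, under neutral, phosphine-free conditions in which the unstrained, doubly branched ring alkene is not a metathesis partner.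

Step 7
Reactants: 8 (2E,4E)-6-methoxy-9-[(3R,6S)-6-propyl-3,6-dihydro-1,2-dioxin-3-yl]nona-2,4-dienal
Product: 10 2-[(3R,6S)-6-methoxy-6-{3-[(3R,6S)-6-propyl-3,6-dihydro-1,2-dioxin-3-yl]propyl}-3,6-dihydro-1,2-dioxin-3-yl]acetaldehyde, via methoxy-trienamine 9 (not isolated)
Conditions: O2, TPP (1 mol %), 530 nm LED, (R)-2-[diphenyl(trimethylsilyloxy)methyl]pyrrolidine (20 mol %), 2-FC6H4CO2H (20 mol %), CH2Cl2, 0 °C, irradiation stopped when 8 is consumed
Reagents that add atoms: dioxygen, O=O
Why: Proposed new method: the (R)-amine condenses with C1 and the iminium ion loses H-6, so both C6 epimers of 8 converge on trienamine 9, in which C3=C4–C5=C6 is a very electron-rich 1-methoxy-4-enamino diene, whereas free 8, the ring A alkene and the O–O bond are inert to singlet oxygen; 1O2 then adds suprafacially across C3 and C6 in an intermolecular [4π+2π] cycloaddition that forms both C–O bonds of ring B in one event, and hydrolysis of the remaining enamine releases 10 and the catalyst. The closest known reaction types are the trienamine-catalysed Diels–Alder and thio-Diels–Alder reactions of 2,4-dienals (bonding at the β and ε carbons), the [4+2] photooxygenation of 1,3-dienes, and the amine-catalysed α-oxygenation of aldehydes with singlet oxygen, which shows that such catalysts tolerate these conditions. C3 is controlled by the catalyst: the CPh2(OSiMe3) group covers one face of the s-trans (E)-enamine, so oxygen reaches C3 from the open face, which for the (R)-amine corresponds to 3R. C6 is relayed from C3 by the suprafacial addition together with the C5=C6 geometry: the E/Z isomers of 9 equilibrate through the iminium ion, and only the (5Z) isomer, with the small OMe inside and the C7 chain outside, reaches the s-cis conformation easily, so the chain ends up cis to the C2 arm and OMe trans to it (6S). The step needs periselectivity ([4+2] at C3/C6 over [2+2] at C1=C2 or C5=C6 and over the ene mode at H-7) and must stop before the enamine of 10 is oxygenated at C2; the push of nitrogen through C2 and C4 to C6, the higher reactivity of the conjugated trienamine and the interruption at consumption of 8 are meant to secure this. A retro-oxa-Michael opening at C3 through the enamine of 10 would correct itself, because re-closure on the iminium ion occurs on the same open face.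

Step 8
Reactants: 10 2-[(3R,6S)-6-methoxy-6-{3-[(3R,6S)-6-propyl-3,6-dihydro-1,2-dioxin-3-yl]propyl}-3,6-dihydro-1,2-dioxin-3-yl]acetaldehyde
Product: 11 2-[(3R,6S)-6-methoxy-6-{3-[(3R,6S)-6-propyl-3,6-dihydro-1,2-dioxin-3-yl]propyl}-3,6-dihydro-1,2-dioxin-3-yl]acetic acid
Conditions: NaClO2, NaH2PO4, 2-methylbut-2-ene, t-BuOH/H2O, 0 °C
Reagents that add atoms: sodium chlorite, [Na+].[O-]Cl=O
Why: The Pinnick oxidation is selective for the aldehyde, is buffered and base-free, and has its hypochlorite scavenged, so the alkenes, both O–O bonds, the peroxyketal and the β-peroxy centre C3 should persist.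

Step 9
Reactants: 11 2-[(3R,6S)-6-methoxy-6-{3-[(3R,6S)-6-propyl-3,6-dihydro-1,2-dioxin-3-yl]propyl}-3,6-dihydro-1,2-dioxin-3-yl]acetic acid
Product: 12 methyl 2-[(3R,6S)-6-methoxy-6-{3-[(3R,6S)-6-propyl-3,6-dihydro-1,2-dioxin-3-yl]propyl}-3,6-dihydro-1,2-dioxin-3-yl]acetate (target)
Conditions: TMSCHN2, toluene/MeOH, 0 °C
Reagents that add atoms: (trimethylsilyl)diazomethane, C[Si](C)(C)C=[N+]=[N-]
Why: Esterification with (trimethylsilyl)diazomethane runs under neutral conditions, so neither β-elimination at C3 nor ionisation at the ketal carbon C6 is provoked.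

Compound list
1 | (2E,4E)-nona-2,4-dienal | CCCC/C=C/C=C/C=O | starting material
2 | (2R)-2-[diphenyl(trimethylsilyloxy)methyl]-1-[(1E,3E,5E)-nona-1,3,5-trien-1-yl]pyrrolidine (trienamine of 1) | C[Si](C)(C)OC(c1ccccc1)(c1ccccc1)[C@H]1CCCN1/C=C/C=C/C=C/CCC | intermediate
3 | 2-[(3R,6S)-6-propyl-3,6-dihydro-1,2-dioxin-3-yl]acetaldehyde | CCC[C@H]1C=C[C@@H](CC=O)OO1 | intermediate
4 | (2E)-4-[(3R,6S)-6-propyl-3,6-dihydro-1,2-dioxin-3-yl]but-2-enal | CCC[C@H]1C=C[C@@H](C/C=C/C=O)OO1 | intermediate
5 | 4-[(3R,6S)-6-propyl-3,6-dihydro-1,2-dioxin-3-yl]butanal | CCC[C@H]1C=C[C@@H](CCCC=O)OO1 | intermediate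
6 | 6-[(3R,6S)-6-propyl-3,6-dihydro-1,2-dioxin-3-yl]hex-1-en-3-ol (carbinol epimers) | CCC[C@H]1C=C[C@@H](CCCC(O)C=C)OO1 | intermediate
7 | (3R,6S)-3-(4-methoxyhex-5-en-1-yl)-6-propyl-3,6-dihydro-1,2-dioxine (ether epimers) | CCC[C@H]1C=C[C@@H](CCCC(OC)C=C)OO1 | intermediate
8 | (2E,4E)-6-methoxy-9-[(3R,6S)-6-propyl-3,6-dihydro-1,2-dioxin-3-yl]nona-2,4-dienal (C6 epimers) | CCC[C@H]1C=C[C@@H](CCCC(OC)/C=C/C=C/C=O)OO1 | intermediate
9 | (2R)-2-[diphenyl(trimethylsilyloxy)methyl]-1-{(1E,3E,5Z)-6-methoxy-9-[(3R,6S)-6-propyl-3,6-dihydro-1,2-dioxin-3-yl]nona-1,3,5-trien-1-yl}pyrrolidine (trienamine of 8) | C[Si](C)(C)OC(c1ccccc1)(c1ccccc1)[C@H]1CCCN1/C=C/C=C/C=C(OC)/CCC[C@H]1OO[C@@H](CCC)C=C1 | intermediate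
10 | 2-[(3R,6S)-6-methoxy-6-{3-[(3R,6S)-6-propyl-3,6-dihydro-1,2-dioxin-3-yl]propyl}-3,6-dihydro-1,2-dioxin-3-yl]acetaldehyde | CCC[C@H]1C=C[C@@H](CCC[C@@]2(OC)C=C[C@@H](CC=O)OO2)OO1 | intermediate
11 | 2-[(3R,6S)-6-methoxy-6-{3-[(3R,6S)-6-propyl-3,6-dihydro-1,2-dioxin-3-yl]propyl}-3,6-dihydro-1,2-dioxin-3-yl]acetic acid | CCC[C@H]1C=C[C@@H](CCC[C@@]2(OC)C=C[C@@H](CC(=O)O)OO2)OO1 | intermediate
12 | methyl 2-[(3R,6S)-6-methoxy-6-{3-[(3R,6S)-6-propyl-3,6-dihydro-1,2-dioxin-3-yl]propyl}-3,6-dihydro-1,2-dioxin-3-yl]acetate | CCC[C@H]1C=C[C@@H](CCC[C@@]2(OC)C=C[C@@H](CC(=O)OC)OO2)OO1 | target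

Total step count: 9. Longest linear sequence: 9 steps (from 1).

Steps most likely to fail

1. Step 7.
- **Risk:** Singlet oxygen may attack the enol ether or enamine double bond in the [2+2] mode, or react in the ene mode. Bonding may start stepwise at remote C6 with loss of facial fidelity. The product aldehyde may be over-oxygenated through its own enamine.
- **Fallback (known chemistry, from 6 back to 12):** Ene–diene cross metathesis of 6 with (2E,4E)-hexa-2,4-dienal gives the 6-hydroxy dienal F1. MnO2 gives the 6-oxo dienal F2.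
- The known amine-catalysed enantioselective peroxidation of enals follows, with the same (R)-amine and 2-methoxypropan-2-yl hydroperoxide. It places oxygen on C3, the β-carbon of the iminium ion, and gives the peroxy enone aldehyde F3.
- Pinnick oxidation gives the acid F4, and TMSCHN2 gives the methyl ester F5. PPTS in MeOH frees the (E)-hydroperoxy enone F6.
- Irradiation isomerises F6 to the (Z)-hydroperoxy enone F7, which closes 6-exo-trig to the dioxinol F8. Acid in MeOH ketalises F8 to 12 and its C6 epimer F9.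
- C6 is here set only under equilibrium control, so F9 is separated and re-equilibrated in acidic MeOH.

2. Step 1.
- **Risk:** The same loss of periselectivity and over-oxygenation as in step 7, and oxidative loss of the catalyst.
- **Fallback (known chemistry, from 1 back to 3):** Pinnick oxidation of 1 gives the dienoic acid F10, and esterification gives the methyl dienoate F11.
- Deconjugative protonation of its lithium trienolate (LDA, DMPU, then AcOH, −78 °C; iodine equilibration of the C5 geometry) gives the 3,5-dienoate F12.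
- Ordinary TPP-sensitised photooxygenation gives the cis endoperoxide ester as the racemate, that is the (3R,6S)-ester F13 and its antipode F14.
- An esterase or lipase kinetic resolution at pH 7 is chosen so that F14 is hydrolysed to the acid F15 and removed by extraction. DIBAL-H at −78 °C takes F13 to 3.

3. Step 6.
- **Risk:** Homodimerisation of the allylic ether, engagement of the proximal C=C of the dienal, or ruthenium-induced decomposition of the peroxide may outrun the cross metathesis.
- **Fallback (from 5 back to 8, replacing steps 4–6):** The whole C1–C5 unit is added as a nucleophile. Hydrozirconation of (E)-5,5-dimethoxypent-3-en-1-yne and transmetalation with Me2Zn are followed by addition to 5, which gives the dienyl carbinol acetal F16.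
- MeOTf with 2,6-di-tert-butylpyridine gives the methyl ether acetal F17. PPTS in wet acetone releases 8.

Further compounds
F1 | step 7 | (2E,4E)-6-hydroxy-9-[(3R,6S)-6-propyl-3,6-dihydro-1,2-dioxin-3-yl]nona-2,4-dienal (C6 epimers) | CCC[C@H]1C=C[C@@H](CCCC(O)/C=C/C=C/C=O)OO1
F2 | step 7 | (2E,4E)-6-oxo-9-[(3R,6S)-6-propyl-3,6-dihydro-1,2-dioxin-3-yl]nona-2,4-dienal | CCC[C@H]1C=C[C@@H](CCCC(=O)/C=C/C=C/C=O)OO1
F3 | step 7 | (3R,4E)-3-[(2-methoxypropan-2-yl)peroxy]-6-oxo-9-[(3R,6S)-6-propyl-3,6-dihydro-1,2-dioxin-3-yl]non-4-enal | CCC[C@H]1C=C[C@@H](CCCC(=O)/C=C/[C@@H](CC=O)OOC(C)(C)OC)OO1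
F4 | step 7 | (3R,4E)-3-[(2-methoxypropan-2-yl)peroxy]-6-oxo-9-[(3R,6S)-6-propyl-3,6-dihydro-1,2-dioxin-3-yl]non-4-enoic acid | CCC[C@H]1C=C[C@@H](CCCC(=O)/C=C/[C@@H](CC(=O)O)OOC(C)(C)OC)OO1
F5 | step 7 | methyl (3R,4E)-3-[(2-methoxypropan-2-yl)peroxy]-6-oxo-9-[(3R,6S)-6-propyl-3,6-dihydro-1,2-dioxin-3-yl]non-4-enoate | CCC[C@H]1C=C[C@@H](CCCC(=O)/C=C/[C@@H](CC(=O)OC)OOC(C)(C)OC)OO1
F6 | step 7 | methyl (3R,4E)-3-hydroperoxy-6-oxo-9-[(3R,6S)-6-propyl-3,6-dihydro-1,2-dioxin-3-yl]non-4-enoate | CCC[C@H]1C=C[C@@H](CCCC(=O)/C=C/[C@@H](CC(=O)OC)OO)OO1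
F7 | step 7 | methyl (3R,4Z)-3-hydroperoxy-6-oxo-9-[(3R,6S)-6-propyl-3,6-dihydro-1,2-dioxin-3-yl]non-4-enoate | CCC[C@H]1C=C[C@@H](CCCC(=O)/C=C\[C@@H](CC(=O)OC)OO)OO1
F8 | step 7 | methyl 2-[(3R)-6-hydroxy-6-{3-[(3R,6S)-6-propyl-3,6-dihydro-1,2-dioxin-3-yl]propyl}-3,6-dihydro-1,2-dioxin-3-yl]acetate (C6 anomers) | CCC[C@H]1C=C[C@@H](CCCC2(O)C=C[C@@H](CC(=O)OC)OO2)OO1
F9 | step 7 | methyl 2-[(3R,6R)-6-methoxy-6-{3-[(3R,6S)-6-propyl-3,6-dihydro-1,2-dioxin-3-yl]propyl}-3,6-dihydro-1,2-dioxin-3-yl]acetate (C6 epimer of 12) | CCC[C@H]1C=C[C@@H](CCC[C@]2(OC)C=C[C@@H](CC(=O)OC)OO2)OO1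
F10 | step 1 | (2E,4E)-nona-2,4-dienoic acid | CCCC/C=C/C=C/C(=O)O
F11 | step 1 | methyl (2E,4E)-nona-2,4-dienoate | CCCC/C=C/C=C/C(=O)OC
F12 | step 1 | methyl (3E,5E)-nona-3,5-dienoate | CCC/C=C/C=C/CC(=O)OC
F13 | step 1 | methyl 2-[(3R,6S)-6-propyl-3,6-dihydro-1,2-dioxin-3-yl]acetate | CCC[C@H]1C=C[C@@H](CC(=O)OC)OO1
F14 | step 1 | methyl 2-[(3S,6R)-6-propyl-3,6-dihydro-1,2-dioxin-3-yl]acetate | CCC[C@@H]1C=C[C@H](CC(=O)OC)OO1
F15 | step 1 | 2-[(3S,6R)-6-propyl-3,6-dihydro-1,2-dioxin-3-yl]acetic acid | CCC[C@@H]1C=C[C@H](CC(=O)O)OO1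
F16 | step 6 | (5E,7E)-9,9-dimethoxy-1-[(3R,6S)-6-propyl-3,6-dihydro-1,2-dioxin-3-yl]nona-5,7-dien-4-ol (carbinol epimers) | CCC[C@H]1C=C[C@@H](CCCC(O)/C=C/C=C/C(OC)OC)OO1
F17 | step 6 | (3R,6S)-3-[(5E,7E)-4,9,9-trimethoxynona-5,7-dien-1-yl]-6-propyl-3,6-dihydro-1,2-dioxine (ether epimers) | CCC[C@H]1C=C[C@@H](CCCC(OC)/C=C/C=C/C(OC)OC)OO1
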